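**Plan**
- Retrosynthesis: the oxolane (O1, C2–C5) is cut at O1–C2 and C2–CH2Ar (carbenoid → oxonium ylide → [1,2]-benzyl shift) to diazoketone 25. Diazoketone 25 is then cut at C2–C3 (acylation of diazomethane), at the C5–O–CH2Ar ether and at C4–C5 (anti-aldol), giving aldehyde 10 and imide 17.
- The dihydrobenzofuran is cut at C2'–C3' (carbenoid C–H insertion), at C3a–C3' (Pd coupling with ethyl diazoacetate) and at its aryl ether, back to 5-iodovanillin and O-benzylvanillin.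
- Enabling feature: C2 of the oxolane carries both ring oxygen O1 and the guaiacylmethyl group and lies next to C3 (a ketone during the synthesis). A guaiacylmethyl ether on the C5 oxygen can therefore hand its benzyl group to a carbenoid carbon that becomes C2 while O1–C2 closes the ring.
- Forward order: dihydrobenzofuran ring first (step 5), C4–C5 joined by aldol (step 11), oxolane ring last (step 16), then C3 reduction and deprotection.
- Stereochemistry: C2'/C3' (cis) from a chiral dirhodium catalyst; C4/C5 from (S)-4-benzyloxazolidin-2-one in a magnesium-catalysed anti-aldol; C2 by equilibration against C5/C4; C3 by hydroxymethyl-directed hydride delivery.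

Key step: step 16

**Remarks**
- The target is read as a (2S,3S,4S,5S) oxolane (2-benzyl and 5-aryl cis, 4-CH2OH trans to both, 3-OH cis to the benzyl group) carrying a 2,3-cis (2R,3R) dihydrobenzofuran. The cis ring is why a carbenoid C–H insertion is used to build it.
- Assumption: Rh2(S-PTTL)4 (dirhodium tetrakis[N-phthaloyl-(S)-tert-leucinate]) is taken to give the (2R,3S) ester 7; the (R)-PTTL complex would be used if the sense of induction proved opposite.
- Compounds 1, 3, 11 and 15 are commercial.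
- Abbreviations: BnV = 4-(benzyloxy)-3-methoxybenzyl. DBF = (2R,3R)-2-[4-(benzyloxy)-3-methoxyphenyl]-3-[(tert-butyldimethylsilyloxy)methyl]-7-methoxy-2,3-dihydro-1-benzofuran-5-yl. DBF(OH) = the same group with a free 3-hydroxymethyl. TBS = tert-butyldimethylsilyl, TBDPS = tert-butyldiphenylsilyl, TES = triethylsilyl.
- Oxolane atoms are numbered O1, C2 (benzyl), C3, C4 (CH2O), C5 (aryl); dihydrobenzofuran atoms are primed.

**Route**

Step 1
Reactants: 1 4-(benzyloxy)-3-methoxybenzaldehyde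
Product: 2 [4-(benzyloxy)-3-methoxyphenyl]methanol
Conditions: NaBH4, MeOH, 0 °C
Reagents that add atoms: none
Why: Borohydride carbonyl reduction converts the aryl aldehyde cleanly into the benzylic alcohol and leaves the benzyl aryl ether untouched.

Step 2
Reactants: 3 4-hydroxy-3-iodo-5-methoxybenzaldehyde (5-iodovanillin); 2 [4-(benzyloxy)-3-methoxyphenyl]methanol
Product: 4 4-(BnV-oxy)-3-iodo-5-methoxybenzaldehyde
Conditions: PPh3, DIAD, THF, 0 °C → rt
Reagents that add atoms: none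
Why: Mitsunobu etherification, in which the acidic phenol (para-formyl, ortho-iodo) displaces the oxyphosphonium of the primary benzylic alcohol, so that no labile electron-rich benzyl halide has to be made.

Step 3
Reactants: 4 4-(BnV-oxy)-3-iodo-5-methoxybenzaldehyde
Product: 5 4-(BnV-oxy)-3-iodo-5-methoxybenzaldehyde dimethyl acetal
Conditions: HC(OMe)3, PPTS (5 mol %), MeOH, rt; Et3N quench
Reagents that add atoms: trimethyl orthoformate COC(OC)OC; methanol CO
Why: Acid-catalysed acetalisation with orthoformate as water scavenger masks the formyl group against the carbenoid and hydride steps ahead, and PPTS is too weak to solvolyse the para-alkoxybenzyl aryl ether.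

Step 4
Reactants: 5 4-(BnV-oxy)-3-iodo-5-methoxybenzaldehyde dimethyl acetal
Product: 6 ethyl 2-diazo-2-[2-(BnV-oxy)-5-(dimethoxymethyl)-3-methoxyphenyl]acetate
Conditions: N2CHCO2Et (2 equiv), Pd(PPh3)4 (5 mol %), Ag2CO3 (0.5 equiv), Et3N, toluene, rt
Reagents that add atoms: ethyl diazoacetate CCOC(=O)C=[N+]=[N-]
Why: Palladium-catalysed cross-coupling of an aryl iodide with ethyl diazoacetate (oxidative addition to zerovalent palladium, base- and silver-assisted palladation of the diazo carbon with the diazo group retained, reductive elimination) installs the aryldiazoacetate at the future C3a in one operation.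

Step 5
Reactants: 6 ethyl 2-diazo-2-[2-(BnV-oxy)-5-(dimethoxymethyl)-3-methoxyphenyl]acetate
Product: 7 ethyl (2R,3S)-2-[4-(benzyloxy)-3-methoxyphenyl]-5-(dimethoxymethyl)-7-methoxy-2,3-dihydro-1-benzofuran-3-carboxylate
Conditions: Rh2(S-PTTL)4 (1 mol %), toluene, −60 °C
Reagents that add atoms: none
Why: Intramolecular dirhodium-carbenoid 1,5-C–H insertion into the doubly activated O–CH2–Ar methylene closes the dihydrofuran ring, the concerted insertion placing ester and aryl cis and the chiral carboxylate ligands selecting one enantiotopic C–H bond to set C2' (R) and C3' (S at the ester level).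

Step 6
Reactants: 7 ethyl (2R,3S)-2-[4-(benzyloxy)-3-methoxyphenyl]-5-(dimethoxymethyl)-7-methoxy-2,3-dihydro-1-benzofuran-3-carboxylate
Product: 9 (2R,3R)-2-[4-(benzyloxy)-3-methoxyphenyl]-3-(hydroxymethyl)-7-methoxy-2,3-dihydro-1-benzofuran-5-carbaldehyde, via hydroxy acetal 8 (not isolated)
Conditions: i-Bu2AlH (2.5 equiv), CH2Cl2, −78 °C; then 1 M aq HCl, THF, 0 °C
Reagents that add atoms: water O
Why: DIBAL-H reduces the ester to the primary alcohol at low temperature without base, so the benzylic C3' centre should keep its cis relationship, and the brief cold aqueous-acid work-up hydrolyses the dimethyl acetal to release the aldehyde.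

Step 7
Reactants: 9 (2R,3R)-2-[4-(benzyloxy)-3-methoxyphenyl]-3-(hydroxymethyl)-7-methoxy-2,3-dihydro-1-benzofuran-5-carbaldehyde
Product: 10 (2R,3R)-2-[4-(benzyloxy)-3-methoxyphenyl]-3-[(tert-butyldimethylsilyloxy)methyl]-7-methoxy-2,3-dihydro-1-benzofuran-5-carbaldehyde
Conditions: t-BuMe2SiCl, imidazole, CH2Cl2, rt
Reagents that add atoms: tert-butyldimethylsilyl chloride CC(C)(C)[Si](C)(C)Cl
Why: Imidazole-promoted silylation of the primary alcohol gives a silyl ether that is stable to the basic, weakly acidic and carbenoid conditions that follow.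

Step 8
Reactants: 11 propane-1,3-diol
Product: 12 3-(tert-butyldiphenylsilyloxy)propan-1-ol
Conditions: NaH (1 equiv), THF, rt; then t-BuPh2SiCl (1 equiv)
Reagents that add atoms: tert-butyldiphenylsilyl chloride CC(C)(C)[Si](Cl)(c1ccccc1)c1ccccc1
Why: Monosilylation of a symmetrical diol through its sparingly soluble monosodium alkoxide should stop at the mono-ether.

Step 9
Reactants: 12 3-(tert-butyldiphenylsilyloxy)propan-1-ol
Product: 14 3-(tert-butyldiphenylsilyloxy)propanoic acid, via aldehyde 13 (not isolated)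
Conditions: TEMPO (0.2 equiv), PhI(OAc)2 (2.2 equiv), MeCN/H2O (1:1), rt
Reagents that add atoms: water O
Why: The oxoammonium-mediated oxidation takes the primary alcohol through the aldehyde hydrate to the acid under nearly neutral conditions that spare the silyl ether.

Step 10
Reactants: 14 3-(tert-butyldiphenylsilyloxy)propanoic acid; 15 (S)-4-benzyloxazolidin-2-one
Product: 17 (S)-4-benzyl-3-[3-(tert-butyldiphenylsilyloxy)propanoyl]oxazolidin-2-one, via mixed pivalic anhydride 16 (not isolated)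
Conditions: t-BuCOCl, Et3N, THF, −20 °C; then LiCl, 15, rt
Reagents that add atoms: none
Why: N-Acylation of the oxazolidinone by a mixed pivalic anhydride under LiCl/Et3N activation attaches the auxiliary without a strong base that could eliminate the β-silyloxy group.

Step 11
Reactants: 17 (S)-4-benzyl-3-[3-(tert-butyldiphenylsilyloxy)propanoyl]oxazolidin-2-one (1.3 equiv); 10 (2R,3R)-2-[4-(benzyloxy)-3-methoxyphenyl]-3-[(tert-butyldimethylsilyloxy)methyl]-7-methoxy-2,3-dihydro-1-benzofuran-5-carbaldehyde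
Product: 19 (S)-4-benzyl-3-[(2R,3S)-3-hydroxy-2-[(TBDPS-oxy)methyl]-3-(DBF)propanoyl]oxazolidin-2-one, via silyl ether 18 (not isolated)
Conditions: MgCl2 (0.2 equiv), Et3N (2 equiv), Me3SiCl (1.5 equiv), EtOAc, rt; then 1 M aq citric acid, THF, 0 °C
Reagents that add atoms: none
Why: Magnesium halide-catalysed anti-aldol reaction of an N-acyloxazolidinone with a non-enolisable aryl aldehyde, in which the chelated Z-magnesium enolate reacts through a boat transition state on the face away from the auxiliary benzyl group to set C4 (R) and C5 (S) anti, silylation of the aldolate drives turnover, and the mild acid work-up removes only the trimethylsilyl group.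

Step 12
Reactants: 2 [4-(benzyloxy)-3-methoxyphenyl]methanol
Product: 20 BnV 2,2,2-trichloroacetimidate
Conditions: Cl3CCN, DBU (cat.), CH2Cl2, 0 °C
Reagents that add atoms: trichloroacetonitrile N#CC(Cl)(Cl)Cl
Why: Base-catalysed addition of the alcohol to trichloroacetonitrile gives the benzyl donor for a non-basic etherification.

Step 13
Reactants: 19 (S)-4-benzyl-3-[(2R,3S)-3-hydroxy-2-[(TBDPS-oxy)methyl]-3-(DBF)propanoyl]oxazolidin-2-one; 20 BnV 2,2,2-trichloroacetimidate (2 equiv)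
Product: 21 (S)-4-benzyl-3-[(2R,3S)-3-(BnV-oxy)-2-[(TBDPS-oxy)methyl]-3-(DBF)propanoyl]oxazolidin-2-one
Conditions: PPTS (0.1 equiv), CH2Cl2, 0 °C → rt
Reagents that add atoms: none
Why: Acid-catalysed trichloroacetimidate benzylation, in which the protonated imidate releases the strongly stabilised dialkoxybenzyl cation to the secondary hydroxyl under conditions that avoid the retro-aldol cleavage a Williamson etherification would cause and that leave the C5–O bond, and hence C5, untouched.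

Step 14
Reactants: 21 (S)-4-benzyl-3-[(2R,3S)-3-(BnV-oxy)-2-[(TBDPS-oxy)methyl]-3-(DBF)propanoyl]oxazolidin-2-one
Product: 23 (2R,3S)-3-(BnV-oxy)-2-[(TBDPS-oxy)methyl]-3-(DBF)propanoic acid, via peroxy acid 22 (not isolated)
Conditions: LiOH, 30% aq H2O2, THF/H2O (3:1), 0 °C; aq Na2SO3; then 1 M HCl to pH 3
Reagents that add atoms: hydrogen peroxide OO
Why: Lithium hydroperoxide attacks the exocyclic imide carbonyl selectively even in hindered acyl oxazolidinones, and sulfite reduction of the peroxy acid gives the acid without epimerisation at C4 at 0 °C.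

Step 15
Reactants: 23 (2R,3S)-3-(BnV-oxy)-2-[(TBDPS-oxy)methyl]-3-(DBF)propanoic acid
Product: 25 (3R,4S)-4-(BnV-oxy)-1-diazo-3-[(TBDPS-oxy)methyl]-4-(DBF)butan-2-one, via mixed carbonic anhydride 24 (not isolated)
Conditions: i-BuOCOCl, N-methylmorpholine, THF, −20 °C; then CH2N2 (excess), Et2O, −20 → 0 °C
Reagents that add atoms: diazomethane C=[N+]=[N-]
Why: C-Acylation of diazomethane by a mixed carbonic anhydride (the first stage of an Arndt–Eistert sequence) forms the C2–C3 bond and the α-diazoketone without exposing the acid-labile benzylic ethers to an acid chloride or HCl.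

Step 16
Reactants: 25 (3R,4S)-4-(BnV-oxy)-1-diazo-3-[(TBDPS-oxy)methyl]-4-(DBF)butan-2-one
Product: 28 (2S,4R,5S)-2-(BnV)-4-[(TBDPS-oxy)methyl]-5-(DBF)oxolan-3-one, via oxonium ylide 26 (not isolated), via C2-epimeric oxolanone 27 (not isolated)
Conditions: Cu(CF3COCHCOCF3)2 (5 mol %), CH2Cl2, reflux, slow addition of 25; then DBU (0.2 equiv), 0 °C
Reagents that add atoms: none
Why: Loss of N2 at copper gives an electrophilic carbenoid at the future C2, which is captured by a lone pair of the C5 ether oxygen to form O1–C2 and the five-membered cyclic oxonium ylide 26 (closure of the O1–C2–C3–C4–C5 ring by attack of the ether oxygen on the metal-bound carbon, a 5-exo-type closure with respect to the copper–carbon bond); homolysis of the exocyclic O–CH2Ar bond then gives a caged pair of a para-alkoxybenzyl radical and the C2 α-keto radical that recombines at carbon to form C2–CH2Ar (Stevens [1,2]-shift). The closest known reaction type is the copper- or rhodium-catalysed conversion of 4-benzyloxy-1-diazobutan-2-ones into 2-benzyloxolan-3-ones. C2 is the only new stereocentre: the benzyl group probably leaves oxygen on the face anti to the C5 aryl group, so part of the material is expected as the 2,5-trans epimer 27, and because C2 lies between O1 and the ketone it is equilibrated with catalytic DBU towards the 2,5-cis, 2,4-trans, 4,5-trans isomer 28, an arrangement controlled by the fixed C5 centre (C4, also enolisable, already holds its favoured trans relation to C5). The step needs ylide formation at the dibenzylic ether oxygen to outrun Buchner-type addition to the C5 arene, C–H insertion and capture by the silyl ether oxygen (also five atoms away), and it needs cleavage of the exocyclic and not the ring C5–O bond. These are secured by the ylide-selective, electron-poor catalyst Cu(CF3COCHCOCF3)2, by the low basicity and bulk of the TBDPS ether oxygen, by the radical stabilisation of the 4-benzyloxy-3-methoxybenzyl group and by the strain of the cyclobutanone that ring contraction would give.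

Step 17
Reactants: 28 (2S,4R,5S)-2-(BnV)-4-[(TBDPS-oxy)methyl]-5-(DBF)oxolan-3-one
Product: 29 (2S,4R,5S)-2-(BnV)-4-(hydroxymethyl)-5-[DBF(OH)]oxolan-3-one
Conditions: Bu4NF, AcOH (1:1, 4 equiv each), THF, 0 °C → rt
Reagents that add atoms: none
Why: Fluoride cleaves both silyl ethers, and the acetic acid buffer keeps the emerging β-hydroxy ketone away from basic fluoride that could cause retro-aldol loss of formaldehyde or dehydration at C4.

Step 18
Reactants: 29 (2S,4R,5S)-2-(BnV)-4-(hydroxymethyl)-5-[DBF(OH)]oxolan-3-one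
Product: 30 (2S,3S,4S,5S)-2-(BnV)-4-(hydroxymethyl)-5-[DBF(OH)]oxolan-3-ol
Conditions: Me4NBH(OAc)3 (5 equiv), MeCN/AcOH (1:1), −20 °C
Reagents that add atoms: none
Why: Hydroxyl-directed triacetoxyborohydride reduction (Evans–Saksena type), in which the C4 hydroxymethyl group binds boron and delivers hydride to C3 from its own face, so the new hydroxyl should be trans to CH2OH and cis to the C2 benzyl group (C3 = S).

Step 19
Reactants: 30 (2S,3S,4S,5S)-2-(BnV)-4-(hydroxymethyl)-5-[DBF(OH)]oxolan-3-ol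
Product: 31 (2S,3S,4S,5S)-2-(4-hydroxy-3-methoxybenzyl)-4-(hydroxymethyl)-5-[(2R,3R)-2-(4-hydroxy-3-methoxyphenyl)-3-(hydroxymethyl)-7-methoxy-2,3-dihydro-1-benzofuran-5-yl]oxolan-3-ol
Conditions: H2 (1 atm), 10% Pd/C, EtOAc, rt, stopped at full conversion
Reagents that add atoms: none
Why: Hydrogenolysis of the two aryl benzyl ethers in a neutral solvent at atmospheric pressure is expected to be much faster than cleavage of the cyclic benzylic C5–O1 and C2'–O1' bonds, which normally needs acid or prolonged reaction.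

**Compound list**

1 | 4-(benzyloxy)-3-methoxybenzaldehyde (O-benzylvanillin) | COc1cc(C=O)ccc1OCc1ccccc1 | starting material
2 | [4-(benzyloxy)-3-methoxyphenyl]methanol | COc1cc(CO)ccc1OCc1ccccc1 | intermediate
3 | 4-hydroxy-3-iodo-5-methoxybenzaldehyde (5-iodovanillin) | COc1cc(C=O)cc(I)c1O | starting material
4 | 4-(BnV-oxy)-3-iodo-5-methoxybenzaldehyde | COc1cc(C=O)cc(I)c1OCc1ccc(OCc2ccccc2)c(OC)c1 | intermediate
5 | 4-(BnV-oxy)-3-iodo-5-methoxybenzaldehyde dimethyl acetal | COc1cc(C(OC)OC)cc(I)c1OCc1ccc(OCc2ccccc2)c(OC)c1 | intermediate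
6 | ethyl 2-diazo-2-[2-(BnV-oxy)-5-(dimethoxymethyl)-3-methoxyphenyl]acetate | CCOC(=O)C(=[N+]=[N-])c1cc(C(OC)OC)cc(OC)c1OCc1ccc(OCc2ccccc2)c(OC)c1 | intermediate
7 | ethyl (2R,3S)-2-[4-(benzyloxy)-3-methoxyphenyl]-5-(dimethoxymethyl)-7-methoxy-2,3-dihydro-1-benzofuran-3-carboxylate (2,3-cis) | COC(OC)c1cc(OC)c2c(c1)[C@H](C(=O)OCC)[C@H](c1ccc(OCc3ccccc3)c(OC)c1)O2 | intermediate
8 | [(2R,3R)-2-[4-(benzyloxy)-3-methoxyphenyl]-5-(dimethoxymethyl)-7-methoxy-2,3-dihydro-1-benzofuran-3-yl]methanol (formed in the flask) | COC(OC)c1cc(OC)c2c(c1)[C@H](CO)[C@H](c1ccc(OCc3ccccc3)c(OC)c1)O2 | intermediate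
9 | (2R,3R)-2-[4-(benzyloxy)-3-methoxyphenyl]-3-(hydroxymethyl)-7-methoxy-2,3-dihydro-1-benzofuran-5-carbaldehyde | O=Cc1cc(OC)c2c(c1)[C@H](CO)[C@H](c1ccc(OCc3ccccc3)c(OC)c1)O2 | intermediate
10 | (2R,3R)-2-[4-(benzyloxy)-3-methoxyphenyl]-3-[(tert-butyldimethylsilyloxy)methyl]-7-methoxy-2,3-dihydro-1-benzofuran-5-carbaldehyde (DBF-CHO) | O=Cc1cc(OC)c2c(c1)[C@H](CO[Si](C)(C)C(C)(C)C)[C@H](c1ccc(OCc3ccccc3)c(OC)c1)O2 | intermediate
11 | propane-1,3-diol | OCCCO | starting material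
12 | 3-(tert-butyldiphenylsilyloxy)propan-1-ol | OCCCO[Si](c1ccccc1)(c1ccccc1)C(C)(C)C | intermediate
13 | 3-(tert-butyldiphenylsilyloxy)propanal (formed in the flask) | O=CCCO[Si](c1ccccc1)(c1ccccc1)C(C)(C)C | intermediate
14 | 3-(tert-butyldiphenylsilyloxy)propanoic acid | OC(=O)CCO[Si](c1ccccc1)(c1ccccc1)C(C)(C)C | intermediate
15 | (S)-4-benzyloxazolidin-2-one | O=C1N[C@@H](Cc2ccccc2)CO1 | starting material
16 | 3-(tert-butyldiphenylsilyloxy)propanoic pivalic anhydride (formed in the flask) | CC(C)(C)C(=O)OC(=O)CCO[Si](c1ccccc1)(c1ccccc1)C(C)(C)C | intermediate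
17 | (S)-4-benzyl-3-[3-(tert-butyldiphenylsilyloxy)propanoyl]oxazolidin-2-one | O=C(CCO[Si](c1ccccc1)(c1ccccc1)C(C)(C)C)N1[C@@H](Cc2ccccc2)COC1=O | intermediate
18 | (S)-4-benzyl-3-[(2R,3S)-2-[(TBDPS-oxy)methyl]-3-(DBF)-3-(trimethylsilyloxy)propanoyl]oxazolidin-2-one (formed in the flask) | O=C(N1[C@@H](Cc2ccccc2)COC1=O)[C@H](CO[Si](c1ccccc1)(c1ccccc1)C(C)(C)C)[C@@H](c1cc(OC)c2c(c1)[C@H](CO[Si](C)(C)C(C)(C)C)[C@H](c1ccc(OCc3ccccc3)c(OC)c1)O2)O[Si](C)(C)C | intermediate
19 | (S)-4-benzyl-3-[(2R,3S)-3-hydroxy-2-[(TBDPS-oxy)methyl]-3-(DBF)propanoyl]oxazolidin-2-one (anti) | O=C(N1[C@@H](Cc2ccccc2)COC1=O)[C@H](CO[Si](c1ccccc1)(c1ccccc1)C(C)(C)C)[C@@H](c1cc(OC)c2c(c1)[C@H](CO[Si](C)(C)C(C)(C)C)[C@H](c1ccc(OCc3ccccc3)c(OC)c1)O2)O | intermediate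
20 | BnV 2,2,2-trichloroacetimidate | COc1cc(COC(=N)C(Cl)(Cl)Cl)ccc1OCc1ccccc1 | intermediate
21 | (S)-4-benzyl-3-[(2R,3S)-3-(BnV-oxy)-2-[(TBDPS-oxy)methyl]-3-(DBF)propanoyl]oxazolidin-2-one | O=C(N1[C@@H](Cc2ccccc2)COC1=O)[C@H](CO[Si](c1ccccc1)(c1ccccc1)C(C)(C)C)[C@@H](c1cc(OC)c2c(c1)[C@H](CO[Si](C)(C)C(C)(C)C)[C@H](c1ccc(OCc3ccccc3)c(OC)c1)O2)OCc1ccc(OCc2ccccc2)c(OC)c1 | intermediate
22 | (2R,3S)-3-(BnV-oxy)-2-[(TBDPS-oxy)methyl]-3-(DBF)propaneperoxoic acid (formed in the flask) | OOC(=O)[C@H](CO[Si](c1ccccc1)(c1ccccc1)C(C)(C)C)[C@@H](c1cc(OC)c2c(c1)[C@H](CO[Si](C)(C)C(C)(C)C)[C@H](c1ccc(OCc3ccccc3)c(OC)c1)O2)OCc1ccc(OCc2ccccc2)c(OC)c1 | intermediate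
23 | (2R,3S)-3-(BnV-oxy)-2-[(TBDPS-oxy)methyl]-3-(DBF)propanoic acid | OC(=O)[C@H](CO[Si](c1ccccc1)(c1ccccc1)C(C)(C)C)[C@@H](c1cc(OC)c2c(c1)[C@H](CO[Si](C)(C)C(C)(C)C)[C@H](c1ccc(OCc3ccccc3)c(OC)c1)O2)OCc1ccc(OCc2ccccc2)c(OC)c1 | intermediate
24 | mixed anhydride of 23 with isobutyl hydrogen carbonate (formed in the flask) | CC(C)COC(=O)OC(=O)[C@H](CO[Si](c1ccccc1)(c1ccccc1)C(C)(C)C)[C@@H](c1cc(OC)c2c(c1)[C@H](CO[Si](C)(C)C(C)(C)C)[C@H](c1ccc(OCc3ccccc3)c(OC)c1)O2)OCc1ccc(OCc2ccccc2)c(OC)c1 | intermediate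
25 | (3R,4S)-4-(BnV-oxy)-1-diazo-3-[(TBDPS-oxy)methyl]-4-(DBF)butan-2-one | [N-]=[N+]=CC(=O)[C@H](CO[Si](c1ccccc1)(c1ccccc1)C(C)(C)C)[C@@H](c1cc(OC)c2c(c1)[C@H](CO[Si](C)(C)C(C)(C)C)[C@H](c1ccc(OCc3ccccc3)c(OC)c1)O2)OCc1ccc(OCc2ccccc2)c(OC)c1 | intermediate
26 | (4R,5S)-1-(BnV)-4-[(TBDPS-oxy)methyl]-5-(DBF)-3-oxooxolan-1-ium-2-ide, the cyclic oxonium ylide (formed in the flask) | [CH-]1[O+](Cc2ccc(OCc3ccccc3)c(OC)c2)[C@H](c2cc(OC)c3c(c2)[C@H](CO[Si](C)(C)C(C)(C)C)[C@H](c2ccc(OCc4ccccc4)c(OC)c2)O3)[C@@H](CO[Si](c2ccccc2)(c2ccccc2)C(C)(C)C)C1=O | intermediate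
27 | (2R,4R,5S)-2-(BnV)-4-[(TBDPS-oxy)methyl]-5-(DBF)oxolan-3-one, the 2,5-trans epimer (formed in the flask) | COc1cc(C[C@H]2O[C@H](c3cc(OC)c4c(c3)[C@H](CO[Si](C)(C)C(C)(C)C)[C@H](c3ccc(OCc5ccccc5)c(OC)c3)O4)[C@@H](CO[Si](c3ccccc3)(c3ccccc3)C(C)(C)C)C2=O)ccc1OCc1ccccc1 | intermediate
28 | (2S,4R,5S)-2-(BnV)-4-[(TBDPS-oxy)methyl]-5-(DBF)oxolan-3-one (2,5-cis, 4,5-trans) | COc1cc(C[C@@H]2O[C@H](c3cc(OC)c4c(c3)[C@H](CO[Si](C)(C)C(C)(C)C)[C@H](c3ccc(OCc5ccccc5)c(OC)c3)O4)[C@@H](CO[Si](c3ccccc3)(c3ccccc3)C(C)(C)C)C2=O)ccc1OCc1ccccc1 | intermediate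
29 | (2S,4R,5S)-2-(BnV)-4-(hydroxymethyl)-5-[DBF(OH)]oxolan-3-one | COc1cc(C[C@@H]2O[C@H](c3cc(OC)c4c(c3)[C@H](CO)[C@H](c3ccc(OCc5ccccc5)c(OC)c3)O4)[C@@H](CO)C2=O)ccc1OCc1ccccc1 | intermediate
30 | (2S,3S,4S,5S)-2-(BnV)-4-(hydroxymethyl)-5-[DBF(OH)]oxolan-3-ol | COc1cc(C[C@@H]2O[C@H](c3cc(OC)c4c(c3)[C@H](CO)[C@H](c3ccc(OCc5ccccc5)c(OC)c3)O4)[C@@H](CO)[C@@H]2O)ccc1OCc1ccccc1 | intermediate
31 | (2S,3S,4S,5S)-2-(4-hydroxy-3-methoxybenzyl)-4-(hydroxymethyl)-5-[(2R,3R)-2-(4-hydroxy-3-methoxyphenyl)-3-(hydroxymethyl)-7-methoxy-2,3-dihydro-1-benzofuran-5-yl]oxolan-3-ol (CNP0179668.1) | COc1cc(C[C@@H]2O[C@H](c3cc(OC)c4c(c3)[C@H](CO)[C@H](c3ccc(O)c(OC)c3)O4)[C@@H](CO)[C@@H]2O)ccc1O | target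

**Totals**
Total step count: 19.
Longest linear sequence: 15 steps (1 → 31 through steps 1–7, 11 and 13–19).

**Steps most likely to fail**

1. Step 16. The carbenoid may be diverted into addition to the C5 arene, C–H insertion or capture by the silyl ether oxygen. The ylide may also break its ring C5–O bond instead of the exocyclic O–CH2 bond. The C2 equilibration may stall at a mixture or set off β-elimination of the silyloxy group at C4. The fallback sets out from 19 and comes back at 28; it closes the ring by O–H insertion and attaches the benzyl group afterwards. Compound 19 would be silylated (Et3SiOTf, 2,6-lutidine, CH2Cl2, −78 °C) to the triethylsilyl ether F1. Hydrolysis with LiOH/H2O2 and sulfite reduction of the peroxy acid F2 would give the acid F3. Isobutyl chloroformate/N-methylmorpholine would give the mixed carbonic anhydride F4, and diazomethane would convert this into the silyloxy diazoketone F5. AcOH-buffered Bu4NF at −20 °C should remove the secondary triethylsilyl group selectively to give the hydroxy diazoketone F6. Rh2(OAc)4 (1 mol %) in CH2Cl2 would close the ring by intramolecular carbenoid O–H insertion to the C2-unsubstituted oxolanone F7. Piperidine-catalysed aldol condensation with aldehyde 1 (only C2 can dehydrate) would give the benzylidene oxolanone F8. Conjugate reduction with [(Ph3P)CuH]6 in toluene, followed by the same DBU equilibration, would return to 28.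

2. Step 11. The magnesium enolate may expel silanolate (E1cB to the acryloyl imide), or anti and facial control may erode with this functionalised acyl group. The fallback sets out from 10 and comes back at 23; it replaces the auxiliary aldol by a catalytic allylation and a later oxidative cleavage. Iridium-catalysed transfer-hydrogenative anti-(hydroxymethyl)allylation of 10 with 4,7-dihydro-1,3-dioxepin-2-one would give the anti vinyl diol F9. The conditions would be [Ir(cod)Cl]2, a SEGPHOS-type bisphosphine of the antipode that delivers the (1S,2R) product, 4-cyano-3-nitrobenzoic acid, K3PO4, i-PrOH, THF, 90 °C. t-BuPh2SiCl/imidazole would silylate the primary hydroxyl to the silyl ether F10. Imidate 20 with catalytic PPTS would give the benzyl ether F11. OsO4 (cat.) with N-methylmorpholine N-oxide would give the vicinal diol F12, which NaIO4 would cleave to the aldehyde F13. Oxidation with NaClO2/NaH2PO4/2-methylbut-2-ene in t-BuOH/H2O would give acid 23.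

3. Step 4. Coupling at the ortho-alkoxy aryl iodide may be slow, and the diazo ester may decompose on palladium (loss of N2, carbene dimerisation). The fallback sets out from 5 and comes back at 6; it separates C–C bond formation from introduction of the diazo group. Negishi coupling of 5 with the Reformatsky reagent BrZnCH2CO2Et (from ethyl bromoacetate and Zn; Pd(dba)2 with a bulky biaryl phosphine, THF, rt) would give the arylacetate F14. Diazo transfer with 4-acetamidobenzenesulfonyl azide and DBU in MeCN would then give 6.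

Further compounds
F1 | step 16 | (S)-4-benzyl-3-[(2R,3S)-2-[(TBDPS-oxy)methyl]-3-(DBF)-3-(triethylsilyloxy)propanoyl]oxazolidin-2-one | O=C(N1[C@@H](Cc2ccccc2)COC1=O)[C@H](CO[Si](c1ccccc1)(c1ccccc1)C(C)(C)C)[C@@H](c1cc(OC)c2c(c1)[C@H](CO[Si](C)(C)C(C)(C)C)[C@H](c1ccc(OCc3ccccc3)c(OC)c1)O2)O[Si](CC)(CC)CC
F2 | step 16 | (2R,3S)-2-[(TBDPS-oxy)methyl]-3-(DBF)-3-(triethylsilyloxy)propaneperoxoic acid (formed in the flask) | OOC(=O)[C@H](CO[Si](c1ccccc1)(c1ccccc1)C(C)(C)C)[C@@H](c1cc(OC)c2c(c1)[C@H](CO[Si](C)(C)C(C)(C)C)[C@H](c1ccc(OCc3ccccc3)c(OC)c1)O2)O[Si](CC)(CC)CC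
F3 | step 16 | (2R,3S)-2-[(TBDPS-oxy)methyl]-3-(DBF)-3-(triethylsilyloxy)propanoic acid | OC(=O)[C@H](CO[Si](c1ccccc1)(c1ccccc1)C(C)(C)C)[C@@H](c1cc(OC)c2c(c1)[C@H](CO[Si](C)(C)C(C)(C)C)[C@H](c1ccc(OCc3ccccc3)c(OC)c1)O2)O[Si](CC)(CC)CC
F4 | step 16 | mixed anhydride of F3 with isobutyl hydrogen carbonate (formed in the flask) | CC(C)COC(=O)OC(=O)[C@H](CO[Si](c1ccccc1)(c1ccccc1)C(C)(C)C)[C@@H](c1cc(OC)c2c(c1)[C@H](CO[Si](C)(C)C(C)(C)C)[C@H](c1ccc(OCc3ccccc3)c(OC)c1)O2)O[Si](CC)(CC)CC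
F5 | step 16 | (3R,4S)-1-diazo-3-[(TBDPS-oxy)methyl]-4-(DBF)-4-(triethylsilyloxy)butan-2-one | [N-]=[N+]=CC(=O)[C@H](CO[Si](c1ccccc1)(c1ccccc1)C(C)(C)C)[C@@H](c1cc(OC)c2c(c1)[C@H](CO[Si](C)(C)C(C)(C)C)[C@H](c1ccc(OCc3ccccc3)c(OC)c1)O2)O[Si](CC)(CC)CC
F6 | step 16 | (3R,4S)-1-diazo-4-hydroxy-3-[(TBDPS-oxy)methyl]-4-(DBF)butan-2-one | [N-]=[N+]=CC(=O)[C@H](CO[Si](c1ccccc1)(c1ccccc1)C(C)(C)C)[C@@H](c1cc(OC)c2c(c1)[C@H](CO[Si](C)(C)C(C)(C)C)[C@H](c1ccc(OCc3ccccc3)c(OC)c1)O2)O
F7 | step 16 | (4R,5S)-4-[(TBDPS-oxy)methyl]-5-(DBF)oxolan-3-one | C1O[C@H](c2cc(OC)c3c(c2)[C@H](CO[Si](C)(C)C(C)(C)C)[C@H](c2ccc(OCc4ccccc4)c(OC)c2)O3)[C@@H](CO[Si](c2ccccc2)(c2ccccc2)C(C)(C)C)C1=O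
F8 | step 16 | (2Z,4R,5S)-2-[4-(benzyloxy)-3-methoxybenzylidene]-4-[(TBDPS-oxy)methyl]-5-(DBF)oxolan-3-one | COc1cc(/C=C2\O[C@H](c3cc(OC)c4c(c3)[C@H](CO[Si](C)(C)C(C)(C)C)[C@H](c3ccc(OCc5ccccc5)c(OC)c3)O4)[C@@H](CO[Si](c3ccccc3)(c3ccccc3)C(C)(C)C)C2=O)ccc1OCc1ccccc1
F9 | step 11 | (1S,2R)-1-(DBF)-2-ethenylpropane-1,3-diol (anti) | C=C[C@H](CO)[C@@H](c1cc(OC)c2c(c1)[C@H](CO[Si](C)(C)C(C)(C)C)[C@H](c1ccc(OCc3ccccc3)c(OC)c1)O2)O
F10 | step 11 | (1S,2R)-2-[(TBDPS-oxy)methyl]-1-(DBF)but-3-en-1-ol | C=C[C@H](CO[Si](c1ccccc1)(c1ccccc1)C(C)(C)C)[C@@H](c1cc(OC)c2c(c1)[C@H](CO[Si](C)(C)C(C)(C)C)[C@H](c1ccc(OCc3ccccc3)c(OC)c1)O2)O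
F11 | step 11 | BnV ether of F10: (3R,4S)-4-(BnV-oxy)-3-[(TBDPS-oxy)methyl]-4-(DBF)but-1-ene | C=C[C@H](CO[Si](c1ccccc1)(c1ccccc1)C(C)(C)C)[C@@H](c1cc(OC)c2c(c1)[C@H](CO[Si](C)(C)C(C)(C)C)[C@H](c1ccc(OCc3ccccc3)c(OC)c1)O2)OCc1ccc(OCc2ccccc2)c(OC)c1
F12 | step 11 | (3S,4S)-4-(BnV-oxy)-3-[(TBDPS-oxy)methyl]-4-(DBF)butane-1,2-diol, both C2 epimers (formed in the flask) | OCC(O)[C@H](CO[Si](c1ccccc1)(c1ccccc1)C(C)(C)C)[C@@H](c1cc(OC)c2c(c1)[C@H](CO[Si](C)(C)C(C)(C)C)[C@H](c1ccc(OCc3ccccc3)c(OC)c1)O2)OCc1ccc(OCc2ccccc2)c(OC)c1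
F13 | step 11 | (2R,3S)-3-(BnV-oxy)-2-[(TBDPS-oxy)methyl]-3-(DBF)propanal | O=C[C@H](CO[Si](c1ccccc1)(c1ccccc1)C(C)(C)C)[C@@H](c1cc(OC)c2c(c1)[C@H](CO[Si](C)(C)C(C)(C)C)[C@H](c1ccc(OCc3ccccc3)c(OC)c1)O2)OCc1ccc(OCc2ccccc2)c(OC)c1
F14 | step 4 | ethyl 2-[2-(BnV-oxy)-5-(dimethoxymethyl)-3-methoxyphenyl]acetate | CCOC(=O)Cc1cc(C(OC)OC)cc(OC)c1OCc1ccc(OCc2ccccc2)c(OC)c1
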